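The earlier runs and the new flask stem from a simulated flask with made-up constants, noise included.

Treat the charge of coupling partner as a budget, and ask of each flask how much of it the starting material will demand.

| flask | starting material | coupling partner | time |
|---|---|---|---|
| north | 200 mM | 300 mM |  |
| north-west | 80.0 mM | 180 mM |  |
| south-east | 200 mM | 900 mM |  |
| south | 600 mM | 300 mM |  |
| south-west | 400 mM | 900 mM | 69 min |

| north run: time / min | north run: [target] / mM | north-west run: time / min | north-west run: [target] / mM | south-east run: time / min | south-east run: [target] / mM | south run: time / min | south run: [target] / mM |
|---|---|---|---|---|---|---|---|
| 14 | 51.6 | 14 | 17.7 | 14 | 49.8 | 14 | 128.3 |
| 28 | 89.9 | 28 | 33.5 | 28 | 84.2 | 28 | 215.3 |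
| 41 | 108.9 | 41 | 38.8 | 41 | 102.6 | 41 | 249.5 |
| 55 | 120.0 | 55 | 43.6 | 55 | 114.6 | 55 | 268.4 |
| 69 | 125.4 | 69 | 45.6 | 69 | 118.8 | 69 | 274.1 |

(readings scatter by 1 mM)

- Overall: starting material + coupling partner -> target.
- Constant volume, constant temperature.
- The analysis sees a species whether free or bound.
- "The second partner" is coupling partner.
- An order is taken over about fifteen percent of the charge, up and down.

* the power of [coupling partner] that the first rate follows, about the charge of the north run; measure it at two percent of starting material made into target
* the power of [starting material] that the first rate follows, about the charge of the north run; measure it at two percent of starting material made into target (one fixed amount of target, the same in the runs compared)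
* target in the south-west run at 69 min, as a share of the starting material charged

The bench rule for a partner in excess is pseudo-first-order: it takes c(coupling partner) as level, and on that assumption the share of starting material made into target by a given time doesn't change with the charge of starting material. We take the south-east run as that end, and at 69 min it stands at 59.4 %. The other end is a ceiling. The overall equation is one to one, so when the partner is the limiting reagent, the share can't pass c(coupling partner)/c(starting material) at the start. We join the two ends by taking the smaller value.

The south-west run asks for 26.4 % of its partner: this share, the target the excess rule asks for over the partner charged, is the partner demand. The north-west run has the same demand and reads 57.0 %, while the north run, at demand 39.6 %, reads 62.7 %. So the rule's figure of 59.4 % lies between these two readings. The south run's demand is 119 %, more than its whole partner charge, so the rule stops there and our join takes the ceiling of 50.0 %. For the south-west run our join gives 59.4 %, above the north-west reading and below the north one.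

The forecast is lower: 56 % (51 % to 60 %), with order 0.2 (0 to 0.4) in coupling partner and 0.88 (0.72 to 1.02) in starting material, on the ground that “The starting material is nearly first order with mild saturation”.

The simulation gives 63.7 %, with orders 0.32 and 0.61.

    starting material → intermediate (0.04914 /min)
    intermediate + coupling partner → target (1.020 /M/min)
    intermediate → side product (0.08160 /min)
    target + coupling partner → side product (0.006900 /M/min)
    starting material + coupling partner ⇌ idle substrate-reagent adduct, settled at all times (1.190 /M)

The south-west target comes to 28.3 % of the partner charged, against a demand of 26.4 % and well below the whole charge, so that flask stands on the excess side of the join. Yet partner still costs it target: without the path from target + coupling partner to side product, the south-west run gives 75.6 % instead of 63.7 %, a loss of 12 percentage points, about a third of what is missing from full conversion. The south run, at demand 119 %, lies beyond the border: at 69 min it reads 45.7 %, under its ceiling, with target at nearly all of the partner charged, 91.4 %.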